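**Retrosynthetic overview**
- The route rests on ring C: C3 and C4 are joined last, as the silyl enol ether of the C4 ketone, by ring-closing metathesis between a vinyl group on C2 and a 1-silyloxyvinyl group on C4a. O1–C2 and the (2S) centre are already in place as a branched allylic aryl ether on ring A.
- Disconnections: C8–prenyl ⇒ O5 prenyl ether (para-Claisen–Cope, last step); C3=C4 ⇒ metathesis; O1–C2 ⇒ iridium-catalysed asymmetric allylic etherification of a ring A phenol with a ring B cinnamyl carbonate.
- Ring A: 3,4,5-trimethoxyphenol is C-acetylated. Its phenol (future O1) is masked as an acetate while the methoxy group ortho to the ketone (future O5) is cleaved and prenylated, so the two oxygens flanking the acetyl group are told apart by construction and not by a selective alkylation.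
- Ring order: rings A and B are bought; ring C is the only ring formed, in the key step.

Key step: step 11

Assumption: the (Sa,Sc,Sc) phosphoramidite is taken to give the (S)-configured branched aryl ether from an (E)-cinnamyl carbonate, in line with the sense of induction recalled for this ligand family with O- and N-nucleophiles; the configuration of 13 is to be confirmed on the first batch and the ligand antipode used if it is the other way round.

**Route**

Step 1
Reactants: 1 3,4,5-trimethoxyphenol
Product: 2 1-(6-hydroxy-2,3,4-trimethoxyphenyl)ethanone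
Conditions: AcOH, BF3·OEt2, 90 °C; then H2O
Reagents that add atoms: acetic acid, CC(=O)O
Why: Friedel–Crafts C-acetylation promoted by BF3 can only take place at the two equivalent positions ortho to the hydroxyl, and the boron-chelated ortho-hydroxy ketone is released on aqueous work-up.

Step 2
Reactants: 2 1-(6-hydroxy-2,3,4-trimethoxyphenyl)ethanone
Product: 3 2-acetyl-3,4,5-trimethoxyphenyl acetate
Conditions: Ac2O, pyridine, DMAP (cat.), CH2Cl2, rt
Reagents that add atoms: acetic anhydride, CC(=O)OC(C)=O
Why: DMAP-catalysed O-acylation should acetylate even the hydrogen-bonded phenol, masking the future O1 so that it stays distinct from the oxygen unveiled in step 3.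

Step 3
Reactants: 3 2-acetyl-3,4,5-trimethoxyphenyl acetate
Product: 4 2-acetyl-3-hydroxy-4,5-dimethoxyphenyl acetate
Conditions: BCl3 (1.5 equiv), CH2Cl2, −78 → 0 °C; then H2O
Reagents that add atoms: none
Why: Chelation-directed ether cleavage, in which BCl3 bound to the ketone oxygen cleaves only the methoxy group ortho to the carbonyl, while the aryl acetate and the two remote methoxy groups are inert to BCl3 at low temperature.

Step 4
Reactants: 4 2-acetyl-3-hydroxy-4,5-dimethoxyphenyl acetate; 5 3-methylbut-2-en-1-ol (prenol)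
Product: 6 2-acetyl-4,5-dimethoxy-3-(3-methylbut-2-enyloxy)phenyl acetate
Conditions: PPh3, DIAD, THF, 0 °C → rt
Reagents that add atoms: none
Why: Mitsunobu etherification alkylates the chelated phenol at oxygen by SN2 attack on the primary allylic oxyphosphonium carbon under neutral conditions, as is known for the 5-hydroxyl of acetylated flavanones, and leaves the aryl acetate untouched.

Step 5
Reactants: 6 2-acetyl-4,5-dimethoxy-3-(3-methylbut-2-enyloxy)phenyl acetate
Product: 7 1-[6-hydroxy-3,4-dimethoxy-2-(3-methylbut-2-enyloxy)phenyl]ethanone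
Conditions: K2CO3 (0.3 equiv), MeOH, 0 °C → rt; aq. NH4Cl
Reagents that add atoms: none
Why: Base-catalysed methanolysis (transesterification) of the aryl acetate is fast at room temperature and touches neither the prenyl ether nor the ketone, freeing the single phenol that becomes O1.

Step 6
Reactants: 8 methyl (E)-4-hydroxycinnamate
Product: 9 methyl (E)-3-[4-(tert-butyldimethylsilyloxy)phenyl]acrylate
Conditions: TBSCl, imidazole, DMF, rt
Reagents that add atoms: tert-butyldimethylsilyl chloride, CC(C)(C)[Si](C)(C)Cl
Why: Imidazole-mediated silylation of a phenol is routine and gives a group that survives hydride, aryloxide and amide base and falls to fluoride at the end.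

Step 7
Reactants: 9 methyl (E)-3-[4-(tert-butyldimethylsilyloxy)phenyl]acrylate
Product: 10 (E)-3-[4-(tert-butyldimethylsilyloxy)phenyl]prop-2-en-1-ol
Conditions: i-Bu2AlH (2.5 equiv), CH2Cl2, −78 °C; Rochelle salt
Reagents that add atoms: none
Why: 1,2-Reduction of the conjugated ester by i-Bu2AlH at low temperature gives the allylic alcohol with the (E) double bond intact.

Step 8
Reactants: 10 (E)-3-[4-(tert-butyldimethylsilyloxy)phenyl]prop-2-en-1-ol
Product: 11 (E)-3-[4-(tert-butyldimethylsilyloxy)phenyl]allyl methyl carbonate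
Conditions: ClCO2Me, pyridine, CH2Cl2, 0 °C
Reagents that add atoms: methyl chloroformate, COC(=O)Cl
Why: O-Acylation with the chloroformate gives the linear methyl carbonate, the standard leaving group for iridium-catalysed allylic substitution.

Step 9
Reactants: 7 1-[6-hydroxy-3,4-dimethoxy-2-(3-methylbut-2-enyloxy)phenyl]ethanone; 11 (E)-3-[4-(tert-butyldimethylsilyloxy)phenyl]allyl methyl carbonate
Product: 13 (S)-1-[2-{1-[4-(tert-butyldimethylsilyloxy)phenyl]allyloxy}-4,5-dimethoxy-6-(3-methylbut-2-enyloxy)phenyl]ethanone, via sodium aryloxide 12 (not isolated)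
Conditions: NaH (1.0 equiv), THF, 0 °C; then 11 (1.3 equiv), [Ir(cod)Cl]2 (2 mol %), (Sa,Sc,Sc)-BINOL-derived N,N-bis(1-phenylethyl)phosphoramidite (4 mol %; pre-activated with n-PrNH2, volatiles removed), THF, rt → 40 °C
Reagents that add atoms: none
Why: Iridium-catalysed asymmetric allylic etherification (Hartwig type), in which the cyclometalated iridium phosphoramidite complex ionises the linear carbonate and the only free aryloxide attacks the aryl-substituted allyl terminus, so that the branched ether forms with its configuration set by the (Sa,Sc,Sc) ligand through face selection of the allyl intermediate.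

Step 10
Reactants: 13 (S)-1-[2-{1-[4-(tert-butyldimethylsilyloxy)phenyl]allyloxy}-4,5-dimethoxy-6-(3-methylbut-2-enyloxy)phenyl]ethanone
Product: 15 (S)-2-[1-(tert-butyldimethylsilyloxy)vinyl]-1-{1-[4-(tert-butyldimethylsilyloxy)phenyl]allyloxy}-4,5-dimethoxy-3-(3-methylbut-2-enyloxy)benzene, via potassium enolate 14 (not isolated)
Conditions: KN(SiMe3)2 (1.1 equiv), THF, −78 °C; TBSCl, −78 → 0 °C; Et3N-buffered work-up
Reagents that add atoms: tert-butyldimethylsilyl chloride, CC(C)(C)[Si](C)(C)Cl
Why: Kinetic deprotonation of the methyl ketone at its only enolisable position and O-silylation of the potassium enolate give the silyl enol ether, while the far less acidic C–H of the allylic ether and the aryl silyl ether are left alone at −78 °C.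

Step 11
Reactants: 15 (S)-2-[1-(tert-butyldimethylsilyloxy)vinyl]-1-{1-[4-(tert-butyldimethylsilyloxy)phenyl]allyloxy}-4,5-dimethoxy-3-(3-methylbut-2-enyloxy)benzene
Product: 16 (2S)-4-(tert-butyldimethylsilyloxy)-2-[4-(tert-butyldimethylsilyloxy)phenyl]-6,7-dimethoxy-5-(3-methylbut-2-enyloxy)-2H-chromene
Conditions: second-generation Grubbs catalyst [1,3-bis(2,4,6-trimethylphenyl)imidazolidin-2-ylidene](PCy3)Cl2Ru=CHPh (10 mol %), degassed PhMe (0.005 M), 70 °C, Ar sparge; filtration through Et3N-deactivated silica
Reagents that add atoms: none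
Why: The ruthenium benzylidene should load onto the only monosubstituted alkene, the vinyl group on C2, and the resulting alkylidene adds across the 1-silyloxyvinyl group on C4a to a ruthenacyclobutane that collapses to the C3=C4 bond while ethylene leaves with the methylidene carrier. The closest known reaction type is ring-closing metathesis of silyl enol ethers with terminal olefins to cyclic silyl enol ethers, including the nitrogen counterpart that gives 4-silyloxy-1,2-dihydroquinolines from N-allyl anilines. Ring C closes as a six-membered ring by metathesis between two groups held ortho to each other on ring A, which leaves C4 at the ketone oxidation level. No stereocentre is formed, and C2 keeps the (S) configuration from step 9 because no bond to it is touched and neither acid nor base is present. Site selectivity among three olefins is needed and is secured by the substrate: the trisubstituted prenyl ether on O5 reacts slowly and could reach the C2 carbene only through a strained bridged macrocycle, and the enol ether cannot initiate productively, so the six-membered closure is the only path open to the carbene. The prenyl group is deliberately kept on O5 at this stage, since on C8 it would sit next to the allylic ether and offer a seven-membered closure with loss of isobutene.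

Step 12
Reactants: 16 (2S)-4-(tert-butyldimethylsilyloxy)-2-[4-(tert-butyldimethylsilyloxy)phenyl]-6,7-dimethoxy-5-(3-methylbut-2-enyloxy)-2H-chromene
Product: 17 (2S)-2-(4-hydroxyphenyl)-6,7-dimethoxy-5-(3-methylbut-2-enyloxy)chroman-4-one
Conditions: Bu4NF/AcOH (1:1.2, 3 equiv), THF, 0 °C
Reagents that add atoms: none
Why: Fluoride-mediated desilylation cleaves both Si–O bonds, and the enolate released from the enol ether is protonated at C3 by the acetic acid buffer before it can open ring C by β-elimination of the O1 phenoxide, so C2 should stay (S).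

Step 13
Reactants: 17 (2S)-2-(4-hydroxyphenyl)-6,7-dimethoxy-5-(3-methylbut-2-enyloxy)chroman-4-one
Product: 20 (2S)-5-hydroxy-2-(4-hydroxyphenyl)-6,7-dimethoxy-8-(3-methylbut-2-enyl)chroman-4-one, via Claisen dienone 18 (not isolated), via Cope dienone 19 (not isolated)
Conditions: Eu(fod)3 [tris(6,6,7,7,8,8,8-heptafluoro-2,2-dimethyloctane-3,5-dionato)europium] (10 mol %), CHCl3, 60 °C
Reagents that add atoms: none
Why: Europium-catalysed para-Claisen–Cope rearrangement, in which the Lewis acid chelated between the C4 carbonyl and O5 triggers the aromatic Claisen shift to C6, the methoxy group there blocks enolisation, a Cope shift carries the side chain with restored prenyl connectivity to C8, and the dienone tautomerises to the hydrogen-bonded C5 phenol without touching any bond to C2.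

**Compound list**
1 | 3,4,5-trimethoxyphenol | COc1cc(O)cc(OC)c1OC | starting material
2 | 1-(6-hydroxy-2,3,4-trimethoxyphenyl)ethanone | CC(=O)c1c(O)cc(OC)c(OC)c1OC | intermediate
3 | 2-acetyl-3,4,5-trimethoxyphenyl acetate | CC(=O)Oc1cc(OC)c(OC)c(OC)c1C(C)=O | intermediate
4 | 2-acetyl-3-hydroxy-4,5-dimethoxyphenyl acetate | CC(=O)Oc1cc(OC)c(OC)c(O)c1C(C)=O | intermediate
5 | 3-methylbut-2-en-1-ol (prenol) | CC(C)=CCO | starting material
6 | 2-acetyl-4,5-dimethoxy-3-(3-methylbut-2-enyloxy)phenyl acetate | CC(=O)Oc1cc(OC)c(OC)c(OCC=C(C)C)c1C(C)=O | intermediate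
7 | 1-[6-hydroxy-3,4-dimethoxy-2-(3-methylbut-2-enyloxy)phenyl]ethanone | CC(=O)c1c(O)cc(OC)c(OC)c1OCC=C(C)C | intermediate
8 | methyl (E)-4-hydroxycinnamate | COC(=O)/C=C/c1ccc(O)cc1 | starting material
9 | methyl (E)-3-[4-(tert-butyldimethylsilyloxy)phenyl]acrylate | COC(=O)/C=C/c1ccc(O[Si](C)(C)C(C)(C)C)cc1 | intermediate
10 | (E)-3-[4-(tert-butyldimethylsilyloxy)phenyl]prop-2-en-1-ol | OC/C=C/c1ccc(O[Si](C)(C)C(C)(C)C)cc1 | intermediate
11 | (E)-3-[4-(tert-butyldimethylsilyloxy)phenyl]allyl methyl carbonate | COC(=O)OC/C=C/c1ccc(O[Si](C)(C)C(C)(C)C)cc1 | intermediate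
12 | sodium 2-acetyl-4,5-dimethoxy-3-(3-methylbut-2-enyloxy)phenolate | CC(=O)c1c([O-])cc(OC)c(OC)c1OCC=C(C)C.[Na+] | intermediate
13 | (S)-1-[2-{1-[4-(tert-butyldimethylsilyloxy)phenyl]allyloxy}-4,5-dimethoxy-6-(3-methylbut-2-enyloxy)phenyl]ethanone | COc1c(OCC=C(C)C)c(C(C)=O)c(cc1OC)O[C@H](c1ccc(O[Si](C)(C)C(C)(C)C)cc1)C=C | intermediate
14 | potassium enolate of 13 | COc1c(OCC=C(C)C)c(C(=C)[O-])c(cc1OC)O[C@H](c1ccc(O[Si](C)(C)C(C)(C)C)cc1)C=C.[K+] | intermediate
15 | (S)-2-[1-(tert-butyldimethylsilyloxy)vinyl]-1-{1-[4-(tert-butyldimethylsilyloxy)phenyl]allyloxy}-4,5-dimethoxy-3-(3-methylbut-2-enyloxy)benzene | COc1c(OCC=C(C)C)c(C(=C)O[Si](C)(C)C(C)(C)C)c(cc1OC)O[C@H](c1ccc(O[Si](C)(C)C(C)(C)C)cc1)C=C | intermediate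
16 | (2S)-4-(tert-butyldimethylsilyloxy)-2-[4-(tert-butyldimethylsilyloxy)phenyl]-6,7-dimethoxy-5-(3-methylbut-2-enyloxy)-2H-chromene | COc1c(OCC=C(C)C)c2c(cc1OC)O[C@H](c1ccc(O[Si](C)(C)C(C)(C)C)cc1)C=C2O[Si](C)(C)C(C)(C)C | intermediate
17 | (2S)-2-(4-hydroxyphenyl)-6,7-dimethoxy-5-(3-methylbut-2-enyloxy)chroman-4-one | COc1c(OCC=C(C)C)c2c(cc1OC)O[C@H](c1ccc(O)cc1)CC2=O | intermediate
18 | (2S)-2-(4-hydroxyphenyl)-6,7-dimethoxy-6-(2-methylbut-3-en-2-yl)-2,3-dihydro-4H-chromene-4,5(6H)-dione (C6 epimers) | COC1(C(C)(C)C=C)C(=O)C2=C(C=C1OC)O[C@H](c1ccc(O)cc1)CC2=O | intermediate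
19 | (2S)-2-(4-hydroxyphenyl)-6,7-dimethoxy-8-(3-methylbut-2-enyl)-2,3-dihydro-4H-chromene-4,5(8H)-dione (C8 epimers) | COC1=C(OC)C(CC=C(C)C)C2=C(C1=O)C(=O)C[C@@H](c1ccc(O)cc1)O2 | intermediate
20 | (2S)-5-hydroxy-2-(4-hydroxyphenyl)-6,7-dimethoxy-8-(3-methylbut-2-enyl)chroman-4-one (CNP0104932.1) | COc1c(O)c2c(c(CC=C(C)C)c1OC)O[C@H](c1ccc(O)cc1)CC2=O | target

**Step count**
Total: 13 steps. Longest linear sequence: 10 steps (steps 1–5 and 9–13); the carbonate branch (steps 6–8) adds 3.

**Steps most likely to fail**

1. Step 11 (ring-closing metathesis). The carbene formed at the C2 vinyl group may fail to engage the electron-rich 1-silyloxyvinyl group, which is flanked by two ortho alkoxy substituents. Dimerisation at the vinyl group, ruthenium hydride isomerisation of the allylic ether or ionisation of the O1–C2 bond could then take over. The fallback builds ring C as a chromone and sets C2 by conjugate addition. It sets out from 7: condensation with N,N-dimethylformamide dimethyl acetal (PhMe, 90 °C) should give (E)-3-(dimethylamino)-1-[6-hydroxy-3,4-dimethoxy-2-(3-methylbut-2-enyloxy)phenyl]prop-2-en-1-one F1. Brief treatment with 1 M HCl in CH2Cl2 at rt closes it, with loss of dimethylamine, to 6,7-dimethoxy-5-(3-methylbut-2-enyloxy)-4H-chromen-4-one F2. Asymmetric conjugate addition of [4-(tert-butyldimethylsilyloxy)phenyl]boronic acid follows (Pd(OCOCF3)2, t-BuPyOx, NH4PF6, H2O, ClCH2CH2Cl, 60 °C), with the ligand enantiomer that delivers the (2S) product, expected to be (R)-t-BuPyOx. It should give (2S)-2-[4-(tert-butyldimethylsilyloxy)phenyl]-6,7-dimethoxy-5-(3-methylbut-2-enyloxy)chroman-4-one F3. Bu4NF/AcOH then releases the phenol, and the route is rejoined at 17.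

2. Step 9 (allylic etherification). The chelated, ortho-acylated aryloxide may attack the allyliridium intermediate slowly, so that reversible ionisation of the electron-rich branched ether at the metal erodes both the branched selectivity and the enantiomeric purity. The fallback takes the C2 centre from a ketone reduction and the O1–C2 bond from a Mitsunobu inversion, and unveils the vinyl group afterwards. It sets out from 7 and commercial 3-chloro-1-(4-hydroxyphenyl)propan-1-one. The latter is silylated (TBSCl, imidazole, DMF) to 1-[4-(tert-butyldimethylsilyloxy)phenyl]-3-chloropropan-1-one F4. CBS reduction (BH3·SMe2, (S)-2-methyl-CBS-oxazaborolidine, THF, 0 °C) should give (R)-1-[4-(tert-butyldimethylsilyloxy)phenyl]-3-chloropropan-1-ol F5. Mitsunobu coupling with 7 (PPh3, DIAD, PhMe, 0 °C) is expected to proceed with inversion to (S)-1-[2-{1-[4-(tert-butyldimethylsilyloxy)phenyl]-3-chloropropoxy}-4,5-dimethoxy-6-(3-methylbut-2-enyloxy)phenyl]ethanone F6. The chloride is displaced by PhSeNa (from PhSeSePh reduced beforehand with NaBH4, EtOH) to give the corresponding (S)-3-(phenylselanyl)propyl ether F7. Oxidation (H2O2, pyridine, CH2Cl2, 0 °C → rt) gives the selenoxide F8, whose syn-elimination unveils the vinyl group, and the route is rejoined at 13.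

3. Step 13 (Claisen–Cope rearrangement). The free phenol may sequester the europium catalyst and, at the temperature then needed, the peri-activated prenyl ether may ionise (loss of the prenyl group) or ring C may open and reclose with epimerisation at C2. The fallback reorders the end game so that the rearrangement runs on a substrate with no free hydroxyl, the substrate type on which this reaction is established. It sets out from 16: 0.5 M aqueous HCl in THF at 0 °C should hydrolyse only the enol silyl ether and give the silyl-protected flavanone F3 described above. Eu(fod)3 in CHCl3 at 60 °C should then move the prenyl group through the silylated C6 dienone F9 and the silylated C8 dienone F10 to (2S)-2-[4-(tert-butyldimethylsilyloxy)phenyl]-5-hydroxy-6,7-dimethoxy-8-(3-methylbut-2-enyl)chroman-4-one F11, in which the C5 hydroxyl is locked by hydrogen bonding to the C4 carbonyl. Bu4NF/AcOH (THF, 0 °C) then removes the aryl silyl ether, and the route is rejoined at 20.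

**Further compounds**
F1 | step 11 | (E)-3-(dimethylamino)-1-[6-hydroxy-3,4-dimethoxy-2-(3-methylbut-2-enyloxy)phenyl]prop-2-en-1-one | CN(C)/C=C/C(=O)c1c(O)cc(OC)c(OC)c1OCC=C(C)C
F2 | step 11 | 6,7-dimethoxy-5-(3-methylbut-2-enyloxy)-4H-chromen-4-one | COc1cc2occc(=O)c2c(OCC=C(C)C)c1OC
F3 | step 11 | (2S)-2-[4-(tert-butyldimethylsilyloxy)phenyl]-6,7-dimethoxy-5-(3-methylbut-2-enyloxy)chroman-4-one | COc1c(OCC=C(C)C)c2c(cc1OC)O[C@H](c1ccc(O[Si](C)(C)C(C)(C)C)cc1)CC2=O
F4 | step 9 | 1-[4-(tert-butyldimethylsilyloxy)phenyl]-3-chloropropan-1-one | O=C(CCCl)c1ccc(O[Si](C)(C)C(C)(C)C)cc1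
F5 | step 9 | (R)-1-[4-(tert-butyldimethylsilyloxy)phenyl]-3-chloropropan-1-ol | O[C@H](CCCl)c1ccc(O[Si](C)(C)C(C)(C)C)cc1
F6 | step 9 | (S)-1-[2-{1-[4-(tert-butyldimethylsilyloxy)phenyl]-3-chloropropoxy}-4,5-dimethoxy-6-(3-methylbut-2-enyloxy)phenyl]ethanone | COc1c(OCC=C(C)C)c(C(C)=O)c(cc1OC)O[C@H](c1ccc(O[Si](C)(C)C(C)(C)C)cc1)CCCl
F7 | step 9 | (S)-1-[2-{1-[4-(tert-butyldimethylsilyloxy)phenyl]-3-(phenylselanyl)propoxy}-4,5-dimethoxy-6-(3-methylbut-2-enyloxy)phenyl]ethanone | COc1c(OCC=C(C)C)c(C(C)=O)c(cc1OC)O[C@H](c1ccc(O[Si](C)(C)C(C)(C)C)cc1)CC[Se]c1ccccc1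
F8 | step 9 | (S)-1-[2-{1-[4-(tert-butyldimethylsilyloxy)phenyl]-3-(phenylseleninyl)propoxy}-4,5-dimethoxy-6-(3-methylbut-2-enyloxy)phenyl]ethanone | COc1c(OCC=C(C)C)c(C(C)=O)c(cc1OC)O[C@H](c1ccc(O[Si](C)(C)C(C)(C)C)cc1)CC[Se](=O)c1ccccc1
F9 | step 13 | (2S)-2-[4-(tert-butyldimethylsilyloxy)phenyl]-6,7-dimethoxy-6-(2-methylbut-3-en-2-yl)-2,3-dihydro-4H-chromene-4,5(6H)-dione | COC1(C(C)(C)C=C)C(=O)C2=C(C=C1OC)O[C@H](c1ccc(O[Si](C)(C)C(C)(C)C)cc1)CC2=O
F10 | step 13 | (2S)-2-[4-(tert-butyldimethylsilyloxy)phenyl]-6,7-dimethoxy-8-(3-methylbut-2-enyl)-2,3-dihydro-4H-chromene-4,5(8H)-dione | COC1=C(OC)C(CC=C(C)C)C2=C(C1=O)C(=O)C[C@@H](c1ccc(O[Si](C)(C)C(C)(C)C)cc1)O2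
F11 | step 13 | (2S)-2-[4-(tert-butyldimethylsilyloxy)phenyl]-5-hydroxy-6,7-dimethoxy-8-(3-methylbut-2-enyl)chroman-4-one | COc1c(O)c2c(c(CC=C(C)C)c1OC)O[C@H](c1ccc(O[Si](C)(C)C(C)(C)C)cc1)CC2=O
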